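## Analysis of the target

Kaempferol 3,7-di-O-sulfate is a flavonol: a 4H-chromen-4-one (ring A fused to pyranone ring C) with a 4-hydroxyphenyl ring B on C2 and oxygen on C3, C5, C7 and C4'. The molecule is flat and has no stereocentre, so the problem is purely positional: four hydroxyls, of which only O3 and O7 carry sulfate. The 5-OH is held to the C4 carbonyl by a six-membered hydrogen bond and is the least acidic and least nucleophilic oxygen, whereas the 7-OH is the most acidic and the 4'-OH is expected to react ahead of the 3-OH, so O4' needs a mask while O5 protects itself. Sulfate monoesters are strong acids, water-soluble, unsuited to silica and cleaved by acid, so they have to be installed last and followed only by a neutral deprotection. Ring A has the phloroglucinol pattern, which is symmetric before ring C is closed, so either ortho oxygen gives the same chromone. The strategy rests on C4: this carbonyl carbon lies between the ring A carbon C4a and the oxygen-bearing C3, and is the only skeletal carbon that belongs to neither aryl fragment. It can therefore enter as carbon monoxide between an aryl halide (C4a) and a ketone α-carbon (C3), giving a 1,3-diketone that already holds every carbon and oxygen of the flavonol at the correct oxidation level.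

## Retrosynthetic reasoning

**17 ⇒ 16 ⇒ 15 (O4'–benzyl bond).** The free acid 17 is the protonated form of the bis(triethylammonium) salt 16, which comes from the 4'-O-benzyl disulfate 15 by cutting the O–CH2Ph bond. Sulfate ester salts survive neutral hydrogenolysis but not acidic or strongly nucleophilic deprotection, so a benzyl ether is the one protecting group that may outlast sulfation. The forward step must cleave it without touching the S–O bonds or the C2–C3 double bond.

**15 ⇒ 14 (the two O–S bonds at O3 and O7).** Both sulfates are removed together to reveal 4'-O-benzylkaempferol 14. Sulfating the finished flavonol lets its own reactivity order choose the sites: O7 first, O3 next, O5 chelated, O4' blocked. This means O3, O5 and O7 need no mutual differentiation earlier and can be unmasked in one operation. The forward step must sulfate twice and stop before O5.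

**14 ⇒ 11 (O1–C2 bond and the C2–C3 double bond).** Ring C is opened at O1–C2, and C2 returns to a ketone. This gives the fully protected 2-oxygenated 1,3-diketone 11, with the free diketone 12 and the hemiketal 13 as unisolated stages on the way forward. All four oxygens of 11 carry the same acetal, so one acid treatment frees them, closes ring C and dehydrates. Ring A is symmetric, so no regiochemical question arises. The benzyl ether must survive the acid.

**11 ⇒ 4 + 9 + 8 (C4a–C4 and C4–C3).** Both bonds to C4 are cut, so C4 becomes carbon monoxide 9. The ring A piece becomes aryl iodide 4, and C2, C3 and ring B become the α-alkoxy ketone 8. Cutting only C4–C3 (a Claisen acylation) would need a hindered 2,6-dioxygenated benzoyl electrophile. Cutting C2–C3 would need an O-to-C acyl shift on a selectively mono-deprotected ring A. The double cut at C4 instead gives two fragments that are each two steps from commercial materials. The forward reaction must form the aroyl–palladium species before any C–C coupling and must keep the acidic product intact in base.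

**4 ⇒ 2 ⇒ 1 (C–I bond, then three O–CH2 bonds).** The iodide comes from tris-acetal 2 through aryllithium 3, and 2 comes from phloroglucinol 1. Each ring C–H of 2 sits between two directing acetal oxygens and the three are equivalent, so one lithiation gives one product.

**8 ⇒ 7 ⇒ 5 (acetal O–CH2 bond, then the C3–O3 bond).** The acetal is removed to give α-hydroxy ketone 7, and the α-oxygen is removed to give 4'-(benzyloxy)acetophenone 5, through the unisolated acetal 6 in the forward direction. O3 is introduced before the coupling so that no oxidation is needed once ring C exists.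

## Alternatives that were turned down

**Alternative 1: reductive closure of ring C at C3–C4.**
- Disconnection: the C3–C4 bond, leading back to the dialdehyde A2, in which an aryl aldehyde on ring A sits ortho to an ether oxygen (O1) carrying a CH(ring B)–CHO unit.
- Forward key step: samarium diiodide A3, a reagent of divalent samarium, reduces the aryl aldehyde of A2 to a ketyl, which adds to the tethered aliphatic aldehyde to give the chromane-3,4-diol A1 as a mixture of stereoisomers.
- For: the closure is intramolecular and runs under neutral conditions. On this point it is stronger than the chosen route, whose key step is an intermolecular three-component coupling on a crowded iodide. It also needs no pressurised gas.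
- Against: A1 lies four electrons below the flavonol. C4 must be oxidised selectively in the presence of the C3 carbinol, and C2–C3 must then be dehydrogenated. Three transient stereocentres give mixtures until that is done. The aliphatic aldehyde of A2 carries an α-aryloxy group, and A3 can equally reduce it to a ketyl that expels the phenoxide and severs the tether. A2 is also an enolisable α-aryl aldehyde that takes several steps to make.
- Comparison: the chosen route gives up the intramolecular advantage but delivers C4 directly as a ketone, so the only operation after the coupling is one acid treatment.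

**Alternative 2: Diels–Alder construction of ring A on a pyranone.**
- Disconnection: C4a–C5 and C8–C8a, leading back to the sulfinylpyranone A5 and the bis(silyloxy)diene A6.
- Forward key step: [4+2] cycloaddition of A5 with A6, after which the sulfinyl and methoxy groups are eliminated and ring A aromatises to the 5,7-dihydroxy-3-(methoxymethoxy)flavone A4.
- For: the ring A oxygenation pattern is fixed by the diene. A4 also emerges with O3 capped and O5/O7 free, a differentiation the chosen route does not provide.
- Against: that differentiation is of no use here, because O3 and O7 must be treated alike and O5 is already set apart by its hydrogen bond. A5 is a fully substituted 2-aryl-3-alkoxy-4-pyranone with an extra sulfinyl group, about as hard to build as the flavonol itself. Its C5–C6 double bond is part of a vinylogous ester and a reluctant dienophile. A6 is sensitive to acid and moisture.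
- Comparison: the chosen route takes ring A intact and symmetric from phloroglucinol 1, so building it from a diene gains nothing and costs steps.

**Alternative 3: biomimetic folding of a pyrone-masked polyketide into ring A.**
- Disconnection: the C4a–C8a bond of ring A, leading back to the 4-hydroxy-2-pyrone A8.
- Forward key step: magnesium dimethoxide A10 in its parent alcohol opens A8 to the triketo ester A9. The C4a carbanion of A9 then attacks the ester carbon C8a (Claisen mode) to give the acylphloroglucinol A7, an α-alkoxy chalcone.
- For: the logic follows the biosynthesis, uses no transition metal and gives ring A with free hydroxyls. On metal-free operation and absence of ring A protecting groups it is stronger than the chosen route.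
- Against: A7 is still a chalcone, so ring C needs an oxa-Michael closure and a further two-electron oxidation next to an unprotected, easily oxidised phloroglucinol ring. The folding of A9 can also take aldol modes or relactonise. Its enone is exposed to conjugate addition by the alkoxide of A10. A8 needs a long linear build-up.
- Comparison: the chosen route spends two protecting-group steps on ring A but confines the uncertainty to one catalytic coupling whose product is already at the flavonol oxidation level.

Key step: step 5

## Route

Assumption: the target is taken as the free bis(hydrogen sulfate) exactly as drawn. Its bis(triethylammonium) salt 16 is the form that would be stored, and the acid is liberated from it only at the very end.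

Step 1
Reactants: 1 phloroglucinol (benzene-1,3,5-triol)
Product: 2 1,3,5-tris(methoxymethoxy)benzene
Conditions: NaH (3.6 equiv), MOMCl (3.6 equiv), DMF, 0 °C → rt
Reagents that add atoms: chloromethyl methyl ether (MOMCl), COCCl
Why: O-alkylation of the phenoxide with a hard oxocarbenium-type electrophile (MOM protection). The acetal directs the lithiation of step 2, withstands the strong base of step 5 and is removed by the same acid that closes ring C.

Step 2
Reactants: 2 1,3,5-tris(methoxymethoxy)benzene
Product: 4 2-iodo-1,3,5-tris(methoxymethoxy)benzene, via [2,4,6-tris(methoxymethoxy)phenyl]lithium 3 (not isolated)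
Conditions: n-BuLi (1.05 equiv), THF, 0 °C; then I2, −78 °C → rt; aq Na2S2O3
Reagents that add atoms: iodine, II; n-butyllithium, [Li]CCCC (lithium of 3 only)
Why: Directed ortho-metalation followed by iodine quench. Every ring C–H lies between two coordinating acetal oxygens and the three are equivalent, so one equivalent of base should give a single aryllithium, and no acid is formed that could touch the acetals.

Step 3
Reactants: 5 1-[4-(benzyloxy)phenyl]ethanone (4'-(benzyloxy)acetophenone)
Product: 7 1-[4-(benzyloxy)phenyl]-2-hydroxyethanone, via 2-[4-(benzyloxy)phenyl]-2,2-dimethoxyethanol 6 (not isolated)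
Conditions: PhI(OAc)2 (1.1 equiv), KOH (3 equiv), MeOH, 0 °C → rt; then 2 M HCl, THF, rt
Reagents that add atoms: water, O (new carbonyl oxygen of 7 on acetal hydrolysis; the hydroxyl oxygen is the former carbonyl oxygen of 5); methanol, CO (the two methoxy groups of 6 only)
Why: Moriarty α-hydroxylation. The enolate attacks the trivalent iodine of PhI(OAc)2, methoxide adds to the carbonyl, and the alkoxide displaces iodobenzene to a methoxy epoxide that methoxide opens to the hydroxy dimethyl acetal; dilute acid then unmasks the ketone. The benzyl ether is inert to both stages.

Step 4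
Reactants: 7 1-[4-(benzyloxy)phenyl]-2-hydroxyethanone
Product: 8 1-[4-(benzyloxy)phenyl]-2-(methoxymethoxy)ethanone
Conditions: MOMCl (1.5 equiv), iPr2NEt (2 equiv), CH2Cl2, 0 °C → rt
Reagents that add atoms: chloromethyl methyl ether (MOMCl), COCCl
Why: MOM protection of a primary alcohol under a hindered amine base, mild enough to avoid α-ketol isomerisation. Giving O3 the same acetal as ring A lets one acid step free all four oxygens later.

Step 5
Reactants: 4 2-iodo-1,3,5-tris(methoxymethoxy)benzene; 8 1-[4-(benzyloxy)phenyl]-2-(methoxymethoxy)ethanone; 9 carbon monoxide
Product: 11 1-[4-(benzyloxy)phenyl]-2-(methoxymethoxy)-3-[2,4,6-tris(methoxymethoxy)phenyl]propane-1,3-dione (racemic), via sodium (Z)-1-[4-(benzyloxy)phenyl]-2-(methoxymethoxy)ethen-1-olate 10 (not isolated)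
Conditions: 8 (2.2 equiv), NaN(SiMe3)2 (2.1 equiv), THF, −78 → 0 °C; then 4 (1 equiv), Pd(dba)2 (5 mol %), DPPP (5 mol %), CO (9, 2–3 bar), THF–dioxane, 80 °C, sealed; AcOH quench, 0 °C
Reagents that add atoms: sodium bis(trimethylsilyl)amide, C[Si](C)(C)[N-][Si](C)(C)C.[Na+] (sodium of 10 only)
Why: Zerovalent palladium ligated by DPPP inserts into the C–I bond of 4, and the electron-rich, doubly ortho-substituted aryl group migrates to coordinated CO, which relieves crowding at the metal and forms C4a–C4 in an aroyl complex of divalent palladium. Enolate 10 replaces iodide and reductive elimination from the cis acyl/enolate complex forms C4–C3 and returns zerovalent palladium; any enol ester from O-acylation is itself an acyl donor toward 10, so both paths should end in the same diketonate. The closest known reaction type is the palladium-catalysed carbonylative α-arylation of aryl alkyl ketones with aryl iodides to 1,3-diketones, in which α-substituted ketones take part. No ring closes. The one new stereocentre, the OMOM-bearing carbon between the two carbonyls, forms racemic with no controlling element and needs none, because it is enolised in the flask and becomes sp2 in step 6. The step needs carbonylative rather than direct arylation: the two ortho OMOM groups slow direct aryl–enolate reductive elimination, and CO under slight pressure makes insertion fast. It also needs the product protected: 11 is far more acidic than 8 and is held as its sodium diketonate by the second equivalent of 10, which blocks a second aroylation and retro-Claisen cleavage. Forming 10 beforehand with 8 in slight excess over the amide leaves no free amide base to react with CO.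

Step 6
Reactants: 11 1-[4-(benzyloxy)phenyl]-2-(methoxymethoxy)-3-[2,4,6-tris(methoxymethoxy)phenyl]propane-1,3-dione
Product: 14 2-[4-(benzyloxy)phenyl]-3,5,7-trihydroxy-4H-chromen-4-one (4'-O-benzylkaempferol), via 1-[4-(benzyloxy)phenyl]-2-hydroxy-3-(2,4,6-trihydroxyphenyl)propane-1,3-dione 12 (not isolated), via 2-[4-(benzyloxy)phenyl]-2,3,5,7-tetrahydroxychroman-4-one 13 (not isolated)
Conditions: HCl (ca. 2 M) in MeOH–THF, 60 °C
Reagents that add atoms: none
Why: Acid-catalysed transacetalisation to methanol removes the four MOM groups. Either ortho hydroxyl of the symmetric ring A then adds to the ring B ketone (6-exo-trig) to give the hemiketal, and loss of water across C2–C3 gives the aromatic pyranone (cyclodehydration of an o-hydroxyaryl 1,3-diketone). The racemic centre of 11 disappears, and the aryl benzyl ether is stable to methanolic HCl.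

Step 7
Reactants: 14 2-[4-(benzyloxy)phenyl]-3,5,7-trihydroxy-4H-chromen-4-one
Product: 15 bis(triethylammonium) 2-[4-(benzyloxy)phenyl]-5-hydroxy-4-oxo-4H-chromene-3,7-diyl bis(sulfate)
Conditions: SO3·NEt3 (5 equiv), Et3N (4 equiv), DMA, 60 °C; Sephadex LH-20 (MeOH)
Reagents that add atoms: sulfur trioxide–triethylamine complex, CC[N+](CC)(CC)S(=O)(=O)[O-]
Why: O-sulfation of phenolic and enolic hydroxyls with an SO3–amine complex. The acidic 7-OH should react first and the 3-OH next, while the 5-OH, locked in its hydrogen bond to the C4 carbonyl, should stay free and O4' is benzylated. Using one amine for reagent and base gives a single counter-ion.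

Step 8
Reactants: 15 bis(triethylammonium) 2-[4-(benzyloxy)phenyl]-5-hydroxy-4-oxo-4H-chromene-3,7-diyl bis(sulfate)
Product: 17 kaempferol 3,7-di-O-sulfate (5-hydroxy-2-(4-hydroxyphenyl)-4-oxo-4H-chromene-3,7-diyl bis(hydrogen sulfate)), via bis(triethylammonium) kaempferol 3,7-di-O-sulfate 16 (not isolated)
Conditions: H2 (1 atm), palladium on carbon (Pd/C, 10%), MeOH–H2O, rt; filter; Dowex 50W (H+ form), H2O, 0–5 °C; freeze-dry at once
Reagents that add atoms: none
Why: Hydrogenolysis of an aryl benzyl ether over Pd/C under neutral conditions, to which sulfate ester salts and the chromone double bond are inert. The sulfonic acid resin then exchanges triethylammonium for protons; the free acid is kept cold and dried immediately because aryl hydrogen sulfates hydrolyse under their own acidity.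

## Compound list

1 | phloroglucinol (benzene-1,3,5-triol) | Oc1cc(O)cc(O)c1 | starting material
2 | 1,3,5-tris(methoxymethoxy)benzene | COCOc1cc(OCOC)cc(OCOC)c1 | intermediate
3 | [2,4,6-tris(methoxymethoxy)phenyl]lithium | [Li]c1c(OCOC)cc(OCOC)cc1OCOC | intermediate (not isolated)
4 | 2-iodo-1,3,5-tris(methoxymethoxy)benzene | COCOc1cc(OCOC)c(I)c(OCOC)c1 | intermediate
5 | 1-[4-(benzyloxy)phenyl]ethanone | CC(=O)c1ccc(OCc2ccccc2)cc1 | starting material
6 | 2-[4-(benzyloxy)phenyl]-2,2-dimethoxyethanol | COC(CO)(OC)c1ccc(OCc2ccccc2)cc1 | intermediate (not isolated)
7 | 1-[4-(benzyloxy)phenyl]-2-hydroxyethanone | O=C(CO)c1ccc(OCc2ccccc2)cc1 | intermediate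
8 | 1-[4-(benzyloxy)phenyl]-2-(methoxymethoxy)ethanone | O=C(COCOC)c1ccc(OCc2ccccc2)cc1 | intermediate
9 | carbon monoxide | [C-]#[O+] | starting material
10 | sodium (Z)-1-[4-(benzyloxy)phenyl]-2-(methoxymethoxy)ethen-1-olate (Z expected from sodium chelation) | [Na+].[O-]/C(=C\OCOC)c1ccc(OCc2ccccc2)cc1 | intermediate (not isolated)
11 | 1-[4-(benzyloxy)phenyl]-2-(methoxymethoxy)-3-[2,4,6-tris(methoxymethoxy)phenyl]propane-1,3-dione (racemic) | O=C(C(OCOC)C(=O)c1ccc(OCc2ccccc2)cc1)c1c(OCOC)cc(OCOC)cc1OCOC | intermediate
12 | 1-[4-(benzyloxy)phenyl]-2-hydroxy-3-(2,4,6-trihydroxyphenyl)propane-1,3-dione (racemic) | O=C(C(O)C(=O)c1ccc(OCc2ccccc2)cc1)c1c(O)cc(O)cc1O | intermediate (not isolated)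
13 | 2-[4-(benzyloxy)phenyl]-2,3,5,7-tetrahydroxychroman-4-one (mixture of diastereomers) | O=C1c2c(O)cc(O)cc2OC(O)(c2ccc(OCc3ccccc3)cc2)C1O | intermediate (not isolated)
14 | 2-[4-(benzyloxy)phenyl]-3,5,7-trihydroxy-4H-chromen-4-one (4'-O-benzylkaempferol) | O=c1c(O)c(-c2ccc(OCc3ccccc3)cc2)oc2cc(O)cc(O)c12 | intermediate
15 | bis(triethylammonium) 2-[4-(benzyloxy)phenyl]-5-hydroxy-4-oxo-4H-chromene-3,7-diyl bis(sulfate) | CC[NH+](CC)CC.CC[NH+](CC)CC.O=c1c(OS(=O)(=O)[O-])c(-c2ccc(OCc3ccccc3)cc2)oc2cc(OS(=O)(=O)[O-])cc(O)c12 | intermediate
16 | bis(triethylammonium) kaempferol 3,7-di-O-sulfate | CC[NH+](CC)CC.CC[NH+](CC)CC.O=c1c(OS(=O)(=O)[O-])c(-c2ccc(O)cc2)oc2cc(OS(=O)(=O)[O-])cc(O)c12 | intermediate (not isolated)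
17 | kaempferol 3,7-di-O-sulfate | O=c1c(OS(=O)(=O)O)c(-c2ccc(O)cc2)oc2cc(OS(=O)(=O)O)cc(O)c12 | target

## Step count and least certain steps

Total: 8 steps. Longest linear sequence: 6 steps (steps 1, 2, 5, 6, 7, 8 from phloroglucinol 1; equally steps 3, 4, 5, 6, 7, 8 from acetophenone 5).

**Step 5 (key step).** The most likely failure is slow turnover with the electron-rich, doubly ortho-substituted iodide. In that case reduction of the C–I bond, self-condensation of the ketone that is regenerated during the reaction, or direct CO-free arylation could outrun the carbonylative coupling. Fallback, a two-stage classical acylation that takes C4 from carbon dioxide: starting from 2, aryllithium 3 is generated as in step 2 and quenched with CO2, then acidified cold with dilute HCl to pH 3–4 to give 2,4,6-tris(methoxymethoxy)benzoic acid F1. Carbonyldiimidazole in THF converts it to (1H-imidazol-1-yl)[2,4,6-tris(methoxymethoxy)phenyl]methanone F2. This is added to two equivalents of enolate 10 (from 8 and NaN(SiMe3)2, THF, −78 → 0 °C), a Claisen-type C-acylation that returns to the route at 11.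

**Step 7.** The most likely failure is incomplete sulfation at the hydrogen-bonded O3, or partial sulfation of O5 under forcing, which would give mixtures of ionic regioisomers that are hard to separate. Fallback through neutral, chromatographable sulfate diesters: starting from 14, 2,2,2-trichloroethyl chlorosulfate with Et3N and DMAP in THF gives 2-[4-(benzyloxy)phenyl]-5-hydroxy-4-oxo-4H-chromene-3,7-diyl bis(2,2,2-trichloroethyl) bis(sulfate) F3, which is purified on silica. Zinc dust and ammonium formate in MeOH then remove both trichloroethyl groups reductively to give diammonium 2-[4-(benzyloxy)phenyl]-5-hydroxy-4-oxo-4H-chromene-3,7-diyl bis(sulfate) F4. This takes the place of 15 under the conditions of step 8, passing through diammonium kaempferol 3,7-di-O-sulfate F5 and returning to the route at 17.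

**Step 6.** The most likely failure is acetal loss running ahead of ring closure. That would leave the fully deprotected, electron-rich α-hydroxy diketone in hot acid, where retro-Claisen methanolysis or capture of the released formaldehyde equivalents by ring A can compete. Fallback that separates deprotection from ring closure: starting from 11, ZnBr2 and propane-1-thiol in CH2Cl2 at 0 °C remove the acetals without protic acid, each leaving as a thioacetal. The product, expected as hemiketal 13 in equilibrium with 12, is isolated and then dehydrated in a separate operation (NaOAc in acetic acid at reflux), returning to the route at 14. This fallback makes no new compound, F0.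

**Step 3.** The most likely failure is incomplete conversion or over-oxidation in the hypervalent iodine step, or self-condensation of the α-hydroxy ketone during acetal hydrolysis. Fallback by halogenation and displacement: starting from 5, CuBr2 in refluxing EtOAc–CHCl3 gives 2-bromo-1-[4-(benzyloxy)phenyl]ethanone F6. Sodium formate in aqueous ethanol at reflux displaces bromide to give 2-[4-(benzyloxy)phenyl]-2-oxoethyl formate F7, which hydrolyses in the same pot and returns to the route at 7.

## Further compounds

F1 | step 5 | 2,4,6-tris(methoxymethoxy)benzoic acid | O=C(O)c1c(OCOC)cc(OCOC)cc1OCOC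
F2 | step 5 | (1H-imidazol-1-yl)[2,4,6-tris(methoxymethoxy)phenyl]methanone | O=C(c1c(OCOC)cc(OCOC)cc1OCOC)n1ccnc1
F3 | step 7 | 2-[4-(benzyloxy)phenyl]-5-hydroxy-4-oxo-4H-chromene-3,7-diyl bis(2,2,2-trichloroethyl) bis(sulfate) | O=c1c(OS(=O)(=O)OCC(Cl)(Cl)Cl)c(-c2ccc(OCc3ccccc3)cc2)oc2cc(OS(=O)(=O)OCC(Cl)(Cl)Cl)cc(O)c12
F4 | step 7 | diammonium 2-[4-(benzyloxy)phenyl]-5-hydroxy-4-oxo-4H-chromene-3,7-diyl bis(sulfate) | [NH4+].[NH4+].O=c1c(OS(=O)(=O)[O-])c(-c2ccc(OCc3ccccc3)cc2)oc2cc(OS(=O)(=O)[O-])cc(O)c12
F5 | step 7 | diammonium kaempferol 3,7-di-O-sulfate | [NH4+].[NH4+].O=c1c(OS(=O)(=O)[O-])c(-c2ccc(O)cc2)oc2cc(OS(=O)(=O)[O-])cc(O)c12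
F0 | step 6 | none | none
F6 | step 3 | 2-bromo-1-[4-(benzyloxy)phenyl]ethanone | O=C(CBr)c1ccc(OCc2ccccc2)cc1
F7 | step 3 | 2-[4-(benzyloxy)phenyl]-2-oxoethyl formate | O=COCC(=O)c1ccc(OCc2ccccc2)cc1
A1 | alternative 1 | 2-[4-(benzyloxy)phenyl]-5,7-bis(methoxymethoxy)chromane-3,4-diol (mixture of stereoisomers) | OC1c2c(OCOC)cc(OCOC)cc2OC(c2ccc(OCc3ccccc3)cc2)C1O
A2 | alternative 1 | 2-{1-[4-(benzyloxy)phenyl]-2-oxoethoxy}-4,6-bis(methoxymethoxy)benzaldehyde (racemic) | O=CC(Oc1cc(OCOC)cc(OCOC)c1C=O)c1ccc(OCc2ccccc2)cc1
A3 | alternative 1 | samarium diiodide | I[Sm]I
A4 | alternative 2 | 2-[4-(benzyloxy)phenyl]-5,7-dihydroxy-3-(methoxymethoxy)-4H-chromen-4-one | O=c1c(OCOC)c(-c2ccc(OCc3ccccc3)cc2)oc2cc(O)cc(O)c12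
A5 | alternative 2 | 2-[4-(benzyloxy)phenyl]-3-(methoxymethoxy)-5-(phenylsulfinyl)-4H-pyran-4-one (racemic at sulfur) | O=c1c(OCOC)c(-c2ccc(OCc3ccccc3)cc2)occ1S(=O)c1ccccc1
A6 | alternative 2 | 1-methoxy-1,3-bis(trimethylsilyloxy)buta-1,3-diene (mixture of geometric isomers) | COC(O[Si](C)(C)C)=CC(=C)O[Si](C)(C)C
A7 | alternative 3 | (Z)-3-[4-(benzyloxy)phenyl]-2-(methoxymethoxy)-1-(2,4,6-trihydroxyphenyl)prop-2-en-1-one | O=C(c1c(O)cc(O)cc1O)/C(OCOC)=C/c1ccc(OCc2ccccc2)cc1
A8 | alternative 3 | 6-[(3Z)-4-[4-(benzyloxy)phenyl]-3-(methoxymethoxy)-2-oxobut-3-en-1-yl]-4-hydroxy-2H-pyran-2-one | O=C(Cc1cc(O)cc(=O)o1)/C(OCOC)=C/c1ccc(OCc2ccccc2)cc1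
A9 | alternative 3 | methyl (8Z)-9-[4-(benzyloxy)phenyl]-8-(methoxymethoxy)-3,5,7-trioxonon-8-enoate | COC(=O)CC(=O)CC(=O)CC(=O)/C(OCOC)=C/c1ccc(OCc2ccccc2)cc1
A10 | alternative 3 | magnesium dimethoxide | C[O-].C[O-].[Mg+2]
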